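# Proposed synthesis of CNP0316493.3: late three-component carbene/phenol/aldehyde union for unit C

## Analysis of the target

The target is a pentameric lignan built on a (7S,7′S,8R,8′R)-syringaresinol core, a cis-fused 3,7-dioxabicyclo[3.3.0]octane with two exo syringyl rings, each phenolic oxygen of which is etherified by C8 of a guaiacylglycerol. It has ten stereocentres: four in the rigid bicycle and three acyclic C7/C8 pairs. Unit A, on one syringyl oxygen, is erythro (7R,8S) and ends in a free guaiacyl phenol. Unit B, on the other, is threo (7S,8S), and its guaiacyl oxygen carries unit C, which is erythro (7S,8R) and again ends in a free phenol. The core is C2-symmetric, so its two syringyl oxygens are homotopic yet must receive different chains, and the three glycerol units are too far apart to relay stereochemistry to one another. Sensitive features are the electron-rich benzylic ethers of the furofuran (acid ionises and epimerises C7/C7′), the three 4-oxygenated benzylic carbinols (quinone methides under base once the phenols are free, benzylic cations under acid) and the oxidisable phenols. The difficulty is therefore not ring construction but the repeated, independently controlled assembly of aryl–O–C8(–C9)–C7(OH)–aryl arrays of differing relative and absolute configuration. The strategy rests on C8 of unit C: it is bonded to the 4-oxygen of the guaiacyl ring of unit B, to the carbinol C7 and to a CH2OH one reduction below a carboxyl group, which is the pattern of a diazoacetate carbon placed between a phenol O–H and the carbonyl of a vanillin derivative.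

## Retrosynthetic reasoning

**24 to 23 to 22.** The last operations only change protecting groups and oxidation level. The free polyol 24 contains three 4-hydroxybenzyl alcohols, so the five silyl ethers of 23 are removed last. In 22, C9 of unit C is still an ethyl ester and the terminal phenol an acetate; one hydride step takes both to the level of 23.

**22 to 18, 19 and 20.** The bonds O–C8 and C7–C8 of unit C are cut together. C8 of unit C is the only glycerol carbon whose ether oxygen belongs to a phenol that can be kept as the single free O–H of a late intermediate. Cutting here removes a complete arylglycerol in one step and reduces two of the three partners to commodity pieces, ethyl diazoacetate 19 and vanillin acetate 20. The forward step must form two bonds and two stereocentres under catalyst control on phenol 18.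

**18 to 17 to 16.** The free guaiacyl phenol of 18 is carried as the allyl ether 17, which can be unmasked without acid, base or fluoride. The hydroxyls of units A and B are silyl ethers, traced back to triol 16.

**16 to 15 to 14.** A boron glycolate aldol gives only the syn adduct, which is the threo arylglycerol. The erythro pattern of unit A is therefore derived from the 4-nitrobenzoate 15, made by inversion at the benzylic C7 of the syn adduct 14. Reduction of 15 removes both auxiliaries and the ester in one operation.

**14 to 11 and 12; 11 to 10 to 6 and 8.** The C7–C8 bonds of units A and B are cut as glycolate aldols. Both C8 centres are S, so one enantiomer of the auxiliary serves both arms and the C2-symmetric bis-imide 6 is a common precursor. The arms are told apart only by the aldehyde (8 for unit B, 12 for unit A) and by the later inversion. The price is one statistical mono-aldol (6 to 10), placed early, where unreacted 6 can be recovered.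

**6 to 3 and 5; 5 to 4.** The two aryl-O–CH2 bonds are cut to the diphenol 3 and the bromoacetyl imide 5, which comes from oxazolidinone 4. Because both phenols are alkylated, no differentiation is needed at this stage.

**3 to 2 to 1.** C8–C8′ and both C7–O bonds of the core are cut in the biomimetic sense, back to two molecules of sinapyl alcohol 1. The dimerisation gives racemic 2, so a resolution to 3 is included.

**8 and 12 to 7.** Both protected aldehydes are one step from vanillin 7.

## Alternatives that were turned down

**Alternative 1:** The core would be cut at C8–C8′ through a cyclobutane. Two molecules of the cinnamoyl imidazole A2 would undergo a sensitised, chiral-acid-controlled head-to-head [2+2] photodimerisation to the all-trans truxinate-type cyclobutane A1. After reduction of the acyl groups, the C7–C7′ bond would be broken oxidatively and both primary alcohols closed onto the benzylic carbons, and debenzylation would then give 3.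
- For it: C8 and C8′ are set catalytically in the absolute sense, so no resolution is needed. On that point it is stronger than the chosen route.
- Against it: the C7–C7′ bond is made only to be destroyed. Its cleavage needs a radical-cation fragmentation followed by a double cyclisation that must also set C7 and C7′, none of which is established for such a substrate. The closing hydrogenolysis of two benzyl ethers endangers the benzylic C–O bonds of the furofuran.
- Comparison: it costs at least five more steps than the two from 1 to 3, carries two uncertain steps instead of one, and ends at the same symmetric diphenol with all three glycerol units still to be attached. The chosen route spends its single speculative step where a whole glycerol unit is gained and backs it with a conventional fallback.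

**Alternative 2:** Both aryl–C7 bonds would be cut. BF3·OEt2 would ionise the bis-lactol diacetate A4 twice, and the arylzinc reagent A5 would add each time from the convex face, giving the bis-silyl ether A3, which is desilylated to 3.
- For it: the step is convergent, the exo,exo arrangement follows from the shape of the bicycle, and the absolute configuration comes from the scaffold. It is as strong as the chosen route on relative control and stronger on absolute control.
- Against it: A4 must first be made enantiopure over several steps. After the first arylation the new electron-rich benzylic ether competes with the remaining acetate for the Lewis acid, so re-ionisation, epimerisation or ring opening can accompany the second substitution.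
- Comparison: it again delivers only the symmetric core, so neither the desymmetrisation nor the glycerol units are addressed. The chosen route accepts a chromatographic resolution in exchange for a two-step core and puts the new chemistry at unit C.

**Alternative 3:** The core would be cut at C8–C8′ and C7′–O. Cp2TiCl, a titanocene chloride of trivalent titanium, would open the epoxide of the epoxy ether A7 to a C8 radical, which cyclises 5-exo onto the cinnamyl alkene. Oxidation of the benzylic C7′ species would then let the C9 alkoxide close the second ring, giving the mono-benzyl mono-silyl furofuran A6.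
- For it: the two syringyl oxygens come out already differentiated and the absolute configuration can come from an asymmetric epoxidation. This answers the symmetry problem better than the statistical step of the chosen route.
- Against it: A7 needs a resolved aryl epoxy carbinol and a separately made cinnamyl partner, roughly eight steps before the cascade. C7′ is set in a cation capture with only thermodynamic bias, and the benzyl ether must later be removed in the presence of benzylic furofuran ethers.
- Comparison: the differentiated core would arrive in more steps than the whole sequence from 1 to the mono-aldol 10, and the glycerol units would still have to be built one by one. The chosen route differentiates by a recyclable statistical reaction on cheap symmetric material and saves a full aldol/inversion/reduction sequence through the three-component step.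

Key step: step 14

## Remarks on the chemistry

- The oxidative dimerisation joins two molecules of 1 into one molecule of 2. It is not enantioselective with simple oxidants, so racemic 2 is resolved by chromatography on a chiral phase and only the (7S,7′S,8R,8′R) enantiomer 3 is carried on.
- The boron glycolate aldol is syn along the acyl chain, which in arylglycerol nomenclature is threo (7S,8S with the (R)-auxiliary). Unit B therefore forms directly, and unit A needs inversion at C7.
- The aldehyde of the key step is used as its acetate 20 rather than as a silyl ether. The acetoxy group makes the carbonyl more electrophilic and is removed in the following hydride step.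

## Route

Step 1
Reactants: 1 sinapyl alcohol (2 equiv; two molecules are joined)
Product: 2 (±)-syringaresinol (racemate, exo,exo-diaryl cis-fused furofuran)
Conditions: laccase (Trametes versicolor), O2, acetone/NaOAc buffer pH 5, rt
Reagents that add atoms: second molecule of sinapyl alcohol 1, COc1cc(/C=C/CO)cc(OC)c1O
Why: Oxidative phenol dehydrodimerisation of two molecules of 1: the phenoxyl radicals couple C8–C8′ because both ortho positions carry methoxy groups, and the bis-quinone methide is trapped by the two primary hydroxyls in two 5-exo closures to the thermodynamically preferred exo,exo-diaryl cis-fused bicycle, as the racemate.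

Step 2
Reactants: 2 (±)-syringaresinol
Product: 3 (7S,7′S,8R,8′R)-syringaresinol
Conditions: preparative SFC, cellulose tris(3,5-dimethylphenylcarbamate) phase, CO2/MeOH; (7S,7′S,8R,8′R) enantiomer collected
Reagents that add atoms: none
Why: Resolution of enantiomers on a chiral stationary phase; no bond is formed, and the identity of the collected enantiomer is to be fixed by comparison of chiroptical data with the natural compound.

Step 3
Reactants: 4 (R)-4-benzyloxazolidin-2-one
Product: 5 (R)-4-benzyl-3-(2-bromoacetyl)oxazolidin-2-one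
Conditions: n-BuLi, THF, −78 °C; BrCH2COBr, −78 → 0 °C
Reagents that add atoms: bromoacetyl bromide, BrCC(Br)=O
Why: N-Acylation of the lithiated oxazolidinone by the acid bromide is far faster at −78 °C than displacement of the primary bromide, and the auxiliary stereocentre is not involved.

Step 4
Reactants: 3 (7S,7′S,8R,8′R)-syringaresinol; 5 (R)-4-benzyl-3-(2-bromoacetyl)oxazolidin-2-one (2.3 equiv)
Product: 6 C2-symmetric bis-glycolyl imide, 4,4′-bis-O-{2-[(4R)-4-benzyl-2-oxooxazolidin-3-yl]-2-oxoethyl}syringaresinol
Conditions: K2CO3, acetone, rt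
Reagents that add atoms: none
Why: Williamson etherification: the syringyl phenoxides displace bromide from the activated α-halo imide, and because both homotopic phenols react the C2 symmetry is kept and no statistical mixture arises.

Step 5
Reactants: 7 vanillin
Product: 8 4-(allyloxy)-3-methoxybenzaldehyde
Conditions: allyl bromide, K2CO3, DMF, rt
Reagents that add atoms: allyl bromide, C=CCBr
Why: Williamson O-allylation of the phenol; the allyl ether marks the one phenol that must later be freed on its own.

Step 6
Reactants: 6 bis-glycolyl imide; 8 4-(allyloxy)-3-methoxybenzaldehyde (1.0 equiv)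
Product: 10 mono-aldol adduct in which one arm is the (2R,3S)-3-[4-(allyloxy)-3-methoxyphenyl]-3-hydroxy-2-aryloxypropanoyl imide (unit B in the 7S,8S sense) and the other arm is the unchanged glycolyl imide, via dibutylboron Z-enolate 9 (not isolated)
Conditions: n-Bu2BOTf (1.0 equiv), i-Pr2NEt (1.2 equiv), CH2Cl2, −78 → 0 °C; 8, −78 → 0 °C; pH 7 buffer, MeOH, H2O2, 0 °C
Reagents that add atoms: none
Why: Evans syn aldol: soft enolisation gives the Z-boron enolate, which adds through a chair Zimmerman–Traxler transition state on the face away from the benzyl group of the auxiliary, setting both centres of unit B (threo). The two imide arms are remote and independent, so one equivalent of boron triflate and aldehyde should give the mono-adduct as the main component of a statistical mixture that separates by polarity, with unreacted 6 recycled.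

Step 7
Reactants: 10 mono-aldol adduct
Product: 11 tert-butyldimethylsilyl ether of 10 at the unit B C7 hydroxyl
Conditions: TBSOTf, 2,6-lutidine, CH2Cl2, −78 → 0 °C
Reagents that add atoms: tert-butyldimethylsilyl triflate, CC(C)(C)[Si](C)(C)OS(=O)(=O)C(F)(F)F
Why: Silylation of the hindered benzylic carbinol with a silyl triflate and a non-nucleophilic base; it installs the final protecting group of unit B C7, blocks retro-aldol, and leaves the later inversion a single hydroxyl to address.

Step 8
Reactants: 7 vanillin
Product: 12 4-(tert-butyldimethylsilyloxy)-3-methoxybenzaldehyde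
Conditions: TBSCl, imidazole, DMF, rt
Reagents that add atoms: tert-butyldimethylsilyl chloride, CC(C)(C)[Si](C)(C)Cl
Why: Standard phenol silylation; a silyl ether is chosen for the guaiacyl phenol of unit A because it survives deallylation and the carbene step and leaves with the other silyl groups at the end.

Step 9
Reactants: 11 silylated mono-aldol adduct; 12 4-(tert-butyldimethylsilyloxy)-3-methoxybenzaldehyde
Product: 14 double aldol adduct whose unit A arm is the (2R,3S)-3-hydroxy-3-[3-methoxy-4-(tert-butyldimethylsilyloxy)phenyl]-2-aryloxypropanoyl imide with free C7 hydroxyl (7S sense) and whose unit B arm is as in 11, via dibutylboron Z-enolate 13 (not isolated)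
Conditions: n-Bu2BOTf (1.3 equiv), i-Pr2NEt (1.5 equiv), CH2Cl2, −78 → 0 °C; 12, −78 → 0 °C; pH 7 buffer, MeOH, H2O2, 0 °C
Reagents that add atoms: none
Why: Second Evans syn aldol on the remaining glycolyl imide; the same auxiliary gives the same facial sense, so C8 of unit A has its final S configuration while C7 is still epimeric. The α-branched unit B imide should not be re-enolised, because allylic strain disfavours its enolate and silanolate is a poor leaving group.

Step 10
Reactants: 14 double aldol adduct
Product: 15 4-nitrobenzoate of 14 with inverted unit A C7 ((2R,3R) acyl configuration, erythro series)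
Conditions: 4-O2NC6H4CO2H, PPh3, DIAD, toluene/THF, −20 °C → rt
Reagents that add atoms: 4-nitrobenzoic acid, OC(=O)c1ccc(cc1)[N+](=O)[O-]
Why: Mitsunobu reaction: the only free hydroxyl is activated as its alkoxyphosphonium ion and displaced with inversion by the carboxylate, converting the syn (threo) adduct into the anti (erythro, 7R) arrangement of unit A. The acidic pronucleophile and low temperature favour substitution over elimination or ionisation.

Step 11
Reactants: 15 inverted 4-nitrobenzoate
Product: 16 triol with the (7R,8S)-diol of unit A and the primary C9 alcohol of unit B (unit B C7 silyl ether, unit A aryl silyl ether and unit B aryl allyl ether retained)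
Conditions: LiBH4, MeOH (stoich.), THF, 0 °C → rt
Reagents that add atoms: none
Why: Reductive auxiliary removal: borohydride attacks the exocyclic imide carbonyls to give both primary alcohols and the recoverable oxazolidinone, and also reduces off the activated aryl ester, so three hydroxyls appear in one operation without any enolisable intermediate at C8.

Step 12
Reactants: 16 triol
Product: 17 pentakis(tert-butyldimethylsilyl) ether carrying the unit B guaiacyl allyl ether
Conditions: TBSOTf, 2,6-lutidine, CH2Cl2, −40 → 0 °C
Reagents that add atoms: tert-butyldimethylsilyl triflate, CC(C)(C)[Si](C)(C)OS(=O)(=O)C(F)(F)F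
Why: Exhaustive silylation of two primary and one secondary hydroxyl; if the guaiacyl silyl ether was partly lost to alkoxide in step 11 it is restored here, so 17 is reached either way.

Step 13
Reactants: 17 pentasilyl allyl ether
Product: 18 silylated core–unit A–unit B phenol with the single free guaiacyl hydroxyl
Conditions: Pd(PPh3)4 (5 mol %), morpholine, THF, rt
Reagents that add atoms: none
Why: Tsuji–Trost-type deallylation: zerovalent palladium ionises the aryl allyl ether to a π-allyl complex that morpholine captures, freeing the phenol under conditions without acid or fluoride that spare the five silyl ethers and the furofuran.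

Step 14
Reactants: 18 silylated phenol; 19 ethyl diazoacetate (2 equiv); 20 4-formyl-2-methoxyphenyl acetate (vanillin acetate, 3 equiv)
Product: 22 silylated target carrying unit C as the ethyl (2S,3S)-2-aryloxy-3-(4-acetoxy-3-methoxyphenyl)-3-hydroxypropanoate (7S,8R after reduction), via protic oxonium ylide 21 (not isolated)
Conditions: Rh2(OAc)4 (2 mol %), (R)-3,3′-bis(2,4,6-triisopropylphenyl)-1,1′-binaphthyl-2,2′-diyl hydrogen phosphate (10 mol %), 4 Å MS, CH2Cl2, −20 °C; 19 added by syringe pump
Reagents that add atoms: none
Why: Proposed new method: the divalent rhodium carboxylate converts 19 into an electrophilic carbene, which is attacked by the only free O–H of 18 to give the metal-associated oxonium ylide 21, an enol equivalent of the aryloxyacetate; instead of the usual 1,2-proton shift its carbon adds to aldehyde 20 held by the chiral phosphoric acid, forming O–C8 and C7–C8 of unit C in one operation. The closest known reaction type is the dirhodium and chiral-acid co-catalysed three-component coupling of aryl diazoacetates, alcohols and aldehydes or imines by ylide trapping; new here are the acceptor-only diazo ester and a phenol as the O–H partner. No ring is closed. C7 and C8 are both set in the C–C bond-forming event, and their relative (anti, erythro) and absolute configuration must be imposed by the phosphate, which is expected to bridge the enol O–H and the aldehyde in a cyclic hydrogen-bonded array; the substrate stereocentres are more than seven bonds away and should exert no bias. Site selectivity is secured by the substrate, since every other oxygen is silylated or etherified. Aldol-type trapping must outrun proton transfer, which is the reason for the acetoxy aldehyde (more electrophilic than a silyloxy one and a poorer partner for carbonyl-ylide formation), its excess, the low temperature and the slow addition of 19. The sense of induction of the acid is to be checked on a simple phenol first and the antipodal acid taken if required.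

Step 15
Reactants: 22 ester–acetate
Product: 23 pentakis(tert-butyldimethylsilyl) ether of the target with unit C fully unmasked
Conditions: LiBH4, THF, 0 °C → rt
Reagents that add atoms: none
Why: Borohydride reduction of the α-aryloxy β-hydroxy ester to the primary C9 alcohol with concurrent reductive cleavage of the aryl acetate; alkyl silyl ethers are inert and neither new stereocentre stays enolisable once the ester is reduced.

Step 16
Reactants: 23 pentasilyl ether
Product: 24 CNP0316493.3 (target)
Conditions: Bu4NF, AcOH (1:1), THF, 0 °C → rt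
Reagents that add atoms: none
Why: Fluoride-mediated global desilylation; buffering with acetic acid keeps the liberated 4-hydroxybenzyl alcohols protonated and so suppresses quinone methide formation and base-induced epimerisation at the benzylic carbons.

## Compound list

1 | sinapyl alcohol | COc1cc(/C=C/CO)cc(OC)c1O | starting material
2 | (±)-syringaresinol (racemate; one enantiomer drawn) | COc1cc(cc(OC)c1O)[C@H]1OC[C@H]2[C@@H]1CO[C@@H]2c1cc(OC)c(O)c(OC)c1 | intermediate
3 | (7S,7′S,8R,8′R)-syringaresinol | COc1cc(cc(OC)c1O)[C@H]1OC[C@H]2[C@@H]1CO[C@@H]2c1cc(OC)c(O)c(OC)c1 | intermediate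
4 | (R)-4-benzyloxazolidin-2-one | O=C1OC[C@@H](Cc2ccccc2)N1 | starting material
5 | (R)-4-benzyl-3-(2-bromoacetyl)oxazolidin-2-one | O=C(CBr)N1[C@H](Cc2ccccc2)COC1=O | intermediate
6 | 4,4′-bis-O-{2-[(4R)-4-benzyl-2-oxooxazolidin-3-yl]-2-oxoethyl}-(7S,7′S,8R,8′R)-syringaresinol | O=C1OC[C@@H](Cc2ccccc2)N1C(=O)COc2c(OC)cc([C@H]3OC[C@H]4[C@@H]3CO[C@@H]4c3cc(OC)c(OCC(=O)N4[C@H](Cc5ccccc5)COC4=O)c(OC)c3)cc2OC | intermediate
7 | vanillin | COc1cc(C=O)ccc1O | starting material
8 | 4-(allyloxy)-3-methoxybenzaldehyde | C=CCOc1ccc(C=O)cc1OC | intermediate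
9 | mono(dibutylboron) Z-enolate of 6 | O=C1OC[C@@H](Cc2ccccc2)N1C(=O)COc2c(OC)cc([C@H]3OC[C@H]4[C@@H]3CO[C@@H]4c3cc(OC)c(O/C=C(\OB(CCCC)CCCC)N4[C@H](Cc5ccccc5)COC4=O)c(OC)c3)cc2OC | intermediate (not isolated)
10 | mono-aldol adduct of 6 with 8 (unit B arm (2R,3S), free C7–OH; other arm glycolyl imide) | O=C1OC[C@@H](Cc2ccccc2)N1C(=O)COc2c(OC)cc([C@H]3OC[C@H]4[C@@H]3CO[C@@H]4c3cc(OC)c(O[C@@H](C(=O)N4[C@H](Cc5ccccc5)COC4=O)[C@@H](O)c4ccc(OCC=C)c(OC)c4)c(OC)c3)cc2OC | intermediate
11 | 10 with the unit B C7 hydroxyl as tert-butyldimethylsilyl ether | O=C1OC[C@@H](Cc2ccccc2)N1C(=O)COc2c(OC)cc([C@H]3OC[C@H]4[C@@H]3CO[C@@H]4c3cc(OC)c(O[C@@H](C(=O)N4[C@H](Cc5ccccc5)COC4=O)[C@@H](O[Si](C)(C)C(C)(C)C)c4ccc(OCC=C)c(OC)c4)c(OC)c3)cc2OC | intermediate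
12 | 4-(tert-butyldimethylsilyloxy)-3-methoxybenzaldehyde | O=Cc1ccc(O[Si](C)(C)C(C)(C)C)c(OC)c1 | intermediate
13 | dibutylboron Z-enolate of the glycolyl imide arm of 11 | CCCCB(CCCC)O/C(=C\Oc2c(OC)cc([C@H]3OC[C@H]4[C@@H]3CO[C@@H]4c3cc(OC)c(O[C@@H](C(=O)N4[C@H](Cc5ccccc5)COC4=O)[C@@H](O[Si](C)(C)C(C)(C)C)c4ccc(OCC=C)c(OC)c4)c(OC)c3)cc2OC)N1[C@H](Cc2ccccc2)COC1=O | intermediate (not isolated)
14 | double aldol adduct (unit A arm (2R,3S), free C7–OH; unit B arm as in 11) | COc1cc([C@H](O)[C@H](C(=O)N2[C@H](Cc3ccccc3)COC2=O)Oc2c(OC)cc([C@H]3OC[C@H]4[C@@H]3CO[C@@H]4c3cc(OC)c(O[C@@H](C(=O)N4[C@H](Cc5ccccc5)COC4=O)[C@@H](O[Si](C)(C)C(C)(C)C)c4ccc(OCC=C)c(OC)c4)c(OC)c3)cc2OC)ccc1O[Si](C)(C)C(C)(C)C | intermediate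
15 | 4-nitrobenzoate of 14 with inverted unit A C7 | COc1cc([C@@H](OC(=O)c2ccc(cc2)[N+](=O)[O-])[C@H](C(=O)N2[C@H](Cc3ccccc3)COC2=O)Oc2c(OC)cc([C@H]3OC[C@H]4[C@@H]3CO[C@@H]4c3cc(OC)c(O[C@@H](C(=O)N4[C@H](Cc5ccccc5)COC4=O)[C@@H](O[Si](C)(C)C(C)(C)C)c4ccc(OCC=C)c(OC)c4)c(OC)c3)cc2OC)ccc1O[Si](C)(C)C(C)(C)C | intermediate
16 | triol (unit A (7R,8S)-diol, unit B C9–OH) | COc1cc([C@@H](O)[C@H](CO)Oc2c(OC)cc([C@H]3OC[C@H]4[C@@H]3CO[C@@H]4c3cc(OC)c(O[C@@H](CO)[C@@H](O[Si](C)(C)C(C)(C)C)c4ccc(OCC=C)c(OC)c4)c(OC)c3)cc2OC)ccc1O[Si](C)(C)C(C)(C)C | intermediate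
17 | pentakis(tert-butyldimethylsilyl) ether with unit B guaiacyl allyl ether | COc1cc([C@@H](O[Si](C)(C)C(C)(C)C)[C@H](CO[Si](C)(C)C(C)(C)C)Oc2c(OC)cc([C@H]3OC[C@H]4[C@@H]3CO[C@@H]4c3cc(OC)c(O[C@@H](CO[Si](C)(C)C(C)(C)C)[C@@H](O[Si](C)(C)C(C)(C)C)c4ccc(OCC=C)c(OC)c4)c(OC)c3)cc2OC)ccc1O[Si](C)(C)C(C)(C)C | intermediate
18 | silylated core–unit A–unit B phenol (free guaiacyl hydroxyl of unit B) | COc1cc([C@@H](O[Si](C)(C)C(C)(C)C)[C@H](CO[Si](C)(C)C(C)(C)C)Oc2c(OC)cc([C@H]3OC[C@H]4[C@@H]3CO[C@@H]4c3cc(OC)c(O[C@@H](CO[Si](C)(C)C(C)(C)C)[C@@H](O[Si](C)(C)C(C)(C)C)c4ccc(O)c(OC)c4)c(OC)c3)cc2OC)ccc1O[Si](C)(C)C(C)(C)C | intermediate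
19 | ethyl diazoacetate | CCOC(=O)C=[N+]=[N-] | starting material
20 | 4-formyl-2-methoxyphenyl acetate (vanillin acetate) | CC(=O)Oc1ccc(C=O)cc1OC | starting material
21 | protic oxonium ylide from 18 and the carbene of 19 (drawn without the metal) | COc1cc([C@@H](O[Si](C)(C)C(C)(C)C)[C@H](CO[Si](C)(C)C(C)(C)C)Oc2c(OC)cc([C@H]3OC[C@H]4[C@@H]3CO[C@@H]4c3cc(OC)c(O[C@@H](CO[Si](C)(C)C(C)(C)C)[C@@H](O[Si](C)(C)C(C)(C)C)c4ccc([OH+][CH-]C(=O)OCC)c(OC)c4)c(OC)c3)cc2OC)ccc1O[Si](C)(C)C(C)(C)C | intermediate (not isolated)
22 | silylated target with unit C as ethyl (2S,3S)-ester, free C7–OH and aryl acetate | COc1cc([C@@H](O[Si](C)(C)C(C)(C)C)[C@H](CO[Si](C)(C)C(C)(C)C)Oc2c(OC)cc([C@H]3OC[C@H]4[C@@H]3CO[C@@H]4c3cc(OC)c(O[C@@H](CO[Si](C)(C)C(C)(C)C)[C@@H](O[Si](C)(C)C(C)(C)C)c4ccc(O[C@H](C(=O)OCC)[C@@H](O)c5ccc(OC(C)=O)c(OC)c5)c(OC)c4)c(OC)c3)cc2OC)ccc1O[Si](C)(C)C(C)(C)C | intermediate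
23 | pentakis(tert-butyldimethylsilyl) ether of the target (unit C free) | COc1cc([C@@H](O[Si](C)(C)C(C)(C)C)[C@H](CO[Si](C)(C)C(C)(C)C)Oc2c(OC)cc([C@H]3OC[C@H]4[C@@H]3CO[C@@H]4c3cc(OC)c(O[C@@H](CO[Si](C)(C)C(C)(C)C)[C@@H](O[Si](C)(C)C(C)(C)C)c4ccc(O[C@H](CO)[C@@H](O)c5ccc(O)c(OC)c5)c(OC)c4)c(OC)c3)cc2OC)ccc1O[Si](C)(C)C(C)(C)C | intermediate
24 | CNP0316493.3 | COc1cc([C@@H](O)[C@H](CO)Oc2c(OC)cc([C@H]3OC[C@H]4[C@@H]3CO[C@@H]4c3cc(OC)c(O[C@@H](CO)[C@@H](O)c4ccc(O[C@H](CO)[C@@H](O)c5ccc(O)c(OC)c5)c(OC)c4)c(OC)c3)cc2OC)ccc1O | target

## Step count and least certain steps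

Total step count: 16. Longest linear sequence: 13 steps from sinapyl alcohol 1 (steps 1, 2, 4, 6, 7 and 9 to 16); steps 3, 5 and 8 prepare side components.

**Step 14 (key step, new method).** The most likely failure is proton transfer within the ylide outrunning carbon–carbon bond formation, so that only O–H insertion takes place. Behind that stand insufficient or wrong-sense control of C7/C8 by the acid against the mismatch-free but unactivated substrate, and carbene dimerisation if addition is too fast. Fallback by known chemistry, setting out from 18 and rejoining the route at 24: phenol 18 is alkylated (K2CO3, acetone) with (S)-4-benzyl-3-(2-bromoacetyl)oxazolidin-2-one F1, made as in step 3 from the antipodal oxazolidinone, to give the aryloxyacetyl imide F2. A boron syn aldol with 12 gives the syn adduct F3, Mitsunobu inversion with 4-nitrobenzoic acid gives the erythro 4-nitrobenzoate F4, and LiBH4 gives the hexasilyl erythro diol F5, which under the conditions of step 16 gives 24.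

**Step 10.** The activated benzylic alkoxyphosphonium ion may undergo β-elimination through the acidic C8–H next to the imide, or ionise at the electron-rich benzylic carbon with loss of stereochemical fidelity. Fallback, setting out from 14 and rejoining at 17: the inversion is moved behind the reduction. LiBH4 converts 14 into the threo triol F6, and TBSCl/imidazole at 0 °C silylates only the two primary hydroxyls to give the mono-carbinol F7. Mitsunobu esterification at the now non-enolisable carbinol gives the inverted 4-nitrobenzoate F8, LiBH4 cleaves the ester to the erythro alcohol F9, and TBSOTf/2,6-lutidine gives 17.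

**Step 6.** Enolisation of the two equivalent imide arms is statistical, so double addition and unreacted 6 lower the throughput, and the separation has to carry the selectivity. Fallback, setting out from 3 and rejoining at 11: the symmetry is broken one stage earlier, where all components are reusable. Alkylation of 3 with a deficit of 5 gives the mono-imide monophenol F10 (recovered 3 is recycled and 6 formed alongside feeds the main line). A boron aldol with 8, with a second equivalent of n-Bu2BOTf masking the phenol, gives the phenolic aldol adduct F11, and TBSOTf gives the bis-silyl compound F12. KHF2 in MeOH cleaves only the aryl silyl ether to the phenol F13, and alkylation with 5 (K2CO3, acetone) gives 11.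

**Step 2.** Peak overlap or low loading capacity on the preparative scale would limit the supply of 3. Fallback, setting out from 2 and rejoining at 3: classical resolution through covalent diastereomers. Acylation of 2 with (1S)-camphanic chloride (pyridine, DMAP) gives the bis-camphanate F14 of the wanted enantiomer and the bis-camphanate F15 of its antipode. These are separated by fractional crystallisation, and K2CO3/MeOH on F14 returns 3.

## Further compounds

F1 | step 14 | (S)-4-benzyl-3-(2-bromoacetyl)oxazolidin-2-one | O=C(CBr)N1[C@@H](Cc2ccccc2)COC1=O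
F2 | step 14 | aryloxyacetyl imide of 18 with the (S)-auxiliary | COc1cc([C@@H](O[Si](C)(C)C(C)(C)C)[C@H](CO[Si](C)(C)C(C)(C)C)Oc2c(OC)cc([C@H]3OC[C@H]4[C@@H]3CO[C@@H]4c3cc(OC)c(O[C@@H](CO[Si](C)(C)C(C)(C)C)[C@@H](O[Si](C)(C)C(C)(C)C)c4ccc(OCC(=O)N5[C@@H](Cc6ccccc6)COC5=O)c(OC)c4)c(OC)c3)cc2OC)ccc1O[Si](C)(C)C(C)(C)C
F3 | step 14 | syn aldol adduct of F2 with 12 ((2S,3R) acyl configuration) | COc1cc([C@@H](O[Si](C)(C)C(C)(C)C)[C@H](CO[Si](C)(C)C(C)(C)C)Oc2c(OC)cc([C@H]3OC[C@H]4[C@@H]3CO[C@@H]4c3cc(OC)c(O[C@@H](CO[Si](C)(C)C(C)(C)C)[C@@H](O[Si](C)(C)C(C)(C)C)c4ccc(O[C@H](C(=O)N5[C@@H](Cc6ccccc6)COC5=O)[C@H](O)c5ccc(O[Si](C)(C)C(C)(C)C)c(OC)c5)c(OC)c4)c(OC)c3)cc2OC)ccc1O[Si](C)(C)C(C)(C)C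
F4 | step 14 | 4-nitrobenzoate of F3 with inverted unit C C7 | COc1cc([C@@H](O[Si](C)(C)C(C)(C)C)[C@H](CO[Si](C)(C)C(C)(C)C)Oc2c(OC)cc([C@H]3OC[C@H]4[C@@H]3CO[C@@H]4c3cc(OC)c(O[C@@H](CO[Si](C)(C)C(C)(C)C)[C@@H](O[Si](C)(C)C(C)(C)C)c4ccc(O[C@H](C(=O)N5[C@@H](Cc6ccccc6)COC5=O)[C@@H](OC(=O)c5ccc(cc5)[N+](=O)[O-])c5ccc(O[Si](C)(C)C(C)(C)C)c(OC)c5)c(OC)c4)c(OC)c3)cc2OC)ccc1O[Si](C)(C)C(C)(C)C
F5 | step 14 | hexakis(tert-butyldimethylsilyl) ether of the target with free unit C (7S,8R)-diol | COc1cc([C@@H](O[Si](C)(C)C(C)(C)C)[C@H](CO[Si](C)(C)C(C)(C)C)Oc2c(OC)cc([C@H]3OC[C@H]4[C@@H]3CO[C@@H]4c3cc(OC)c(O[C@@H](CO[Si](C)(C)C(C)(C)C)[C@@H](O[Si](C)(C)C(C)(C)C)c4ccc(O[C@H](CO)[C@@H](O)c5ccc(O[Si](C)(C)C(C)(C)C)c(OC)c5)c(OC)c4)c(OC)c3)cc2OC)ccc1O[Si](C)(C)C(C)(C)C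
F6 | step 10 | threo triol from reduction of 14 (unit A (7S,8S)-diol, unit B C9–OH) | COc1cc([C@H](O)[C@H](CO)Oc2c(OC)cc([C@H]3OC[C@H]4[C@@H]3CO[C@@H]4c3cc(OC)c(O[C@@H](CO)[C@@H](O[Si](C)(C)C(C)(C)C)c4ccc(OCC=C)c(OC)c4)c(OC)c3)cc2OC)ccc1O[Si](C)(C)C(C)(C)C
F7 | step 10 | F6 with both primary hydroxyls silylated (free unit A C7–OH, 7S) | COc1cc([C@H](O)[C@H](CO[Si](C)(C)C(C)(C)C)Oc2c(OC)cc([C@H]3OC[C@H]4[C@@H]3CO[C@@H]4c3cc(OC)c(O[C@@H](CO[Si](C)(C)C(C)(C)C)[C@@H](O[Si](C)(C)C(C)(C)C)c4ccc(OCC=C)c(OC)c4)c(OC)c3)cc2OC)ccc1O[Si](C)(C)C(C)(C)C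
F8 | step 10 | inverted 4-nitrobenzoate of F7 (unit A 7R) | COc1cc([C@@H](OC(=O)c2ccc(cc2)[N+](=O)[O-])[C@H](CO[Si](C)(C)C(C)(C)C)Oc2c(OC)cc([C@H]3OC[C@H]4[C@@H]3CO[C@@H]4c3cc(OC)c(O[C@@H](CO[Si](C)(C)C(C)(C)C)[C@@H](O[Si](C)(C)C(C)(C)C)c4ccc(OCC=C)c(OC)c4)c(OC)c3)cc2OC)ccc1O[Si](C)(C)C(C)(C)C
F9 | step 10 | erythro alcohol from F8 (free unit A C7–OH, 7R) | COc1cc([C@@H](O)[C@H](CO[Si](C)(C)C(C)(C)C)Oc2c(OC)cc([C@H]3OC[C@H]4[C@@H]3CO[C@@H]4c3cc(OC)c(O[C@@H](CO[Si](C)(C)C(C)(C)C)[C@@H](O[Si](C)(C)C(C)(C)C)c4ccc(OCC=C)c(OC)c4)c(OC)c3)cc2OC)ccc1O[Si](C)(C)C(C)(C)C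
F10 | step 6 | mono-glycolyl imide monophenol of 3 | COc1cc(cc(OC)c1O)[C@H]1OC[C@H]2[C@@H]1CO[C@@H]2c1cc(OC)c(OCC(=O)N2[C@H](Cc3ccccc3)COC2=O)c(OC)c1
F11 | step 6 | aldol adduct of F10 with 8 (free syringyl phenol and free C7–OH) | COc1cc(cc(OC)c1O)[C@H]1OC[C@H]2[C@@H]1CO[C@@H]2c1cc(OC)c(O[C@@H](C(=O)N2[C@H](Cc3ccccc3)COC2=O)[C@@H](O)c2ccc(OCC=C)c(OC)c2)c(OC)c1
F12 | step 6 | bis(tert-butyldimethylsilyl) derivative of F11 (syringyl O and C7–O) | COc1cc(cc(OC)c1O[Si](C)(C)C(C)(C)C)[C@H]1OC[C@H]2[C@@H]1CO[C@@H]2c1cc(OC)c(O[C@@H](C(=O)N2[C@H](Cc3ccccc3)COC2=O)[C@@H](O[Si](C)(C)C(C)(C)C)c2ccc(OCC=C)c(OC)c2)c(OC)c1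
F13 | step 6 | phenol from selective aryl desilylation of F12 | COc1cc(cc(OC)c1O)[C@H]1OC[C@H]2[C@@H]1CO[C@@H]2c1cc(OC)c(O[C@@H](C(=O)N2[C@H](Cc3ccccc3)COC2=O)[C@@H](O[Si](C)(C)C(C)(C)C)c2ccc(OCC=C)c(OC)c2)c(OC)c1
F14 | step 2 | bis[(1S)-camphanate] of (7S,7′S,8R,8′R)-syringaresinol | COc1cc(cc(OC)c1OC(=O)[C@@]12CC[C@@](C)(C(=O)O1)C2(C)C)[C@H]1OC[C@H]2[C@@H]1CO[C@@H]2c1cc(OC)c(OC(=O)[C@@]34CC[C@@](C)(C(=O)O3)C4(C)C)c(OC)c1
F15 | step 2 | bis[(1S)-camphanate] of (7R,7′R,8S,8′S)-syringaresinol | COc1cc(cc(OC)c1OC(=O)[C@@]12CC[C@@](C)(C(=O)O1)C2(C)C)[C@@H]1OC[C@@H]2[C@H]1CO[C@H]2c1cc(OC)c(OC(=O)[C@@]34CC[C@@](C)(C(=O)O3)C4(C)C)c(OC)c1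
A1 | alternative 1 | all-trans 1,2-bis(1-methylimidazol-2-ylcarbonyl)-3,4-bis(4-benzyloxy-3,5-dimethoxyphenyl)cyclobutane | O=C(c1nccn1C)[C@@H]1[C@@H](c2cc(OC)c(OCc3ccccc3)c(OC)c2)[C@H](c2cc(OC)c(OCc3ccccc3)c(OC)c2)[C@H]1C(=O)c1nccn1C
A2 | alternative 1 | (E)-3-(4-benzyloxy-3,5-dimethoxyphenyl)-1-(1-methylimidazol-2-yl)prop-2-en-1-one | Cn1ccnc1C(=O)/C=C/c1cc(OC)c(OCc2ccccc2)c(OC)c1
A3 | alternative 2 | (7S,7′S,8R,8′R)-syringaresinol bis(tert-butyldimethylsilyl) ether | COc1cc(cc(OC)c1O[Si](C)(C)C(C)(C)C)[C@H]1OC[C@H]2[C@@H]1CO[C@@H]2c1cc(OC)c(O[Si](C)(C)C(C)(C)C)c(OC)c1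
A4 | alternative 2 | cis-fused 3,7-dioxabicyclo[3.3.0]octane-2,6-diyl diacetate (ring-fusion carbons as in 3, anomeric centres unspecified) | CC(=O)OC1OC[C@H]2[C@@H]1COC2OC(C)=O
A5 | alternative 2 | [4-(tert-butyldimethylsilyloxy)-3,5-dimethoxyphenyl]zinc chloride | COc1cc([Zn]Cl)cc(OC)c1O[Si](C)(C)C(C)(C)C
A6 | alternative 3 | (7S,7′S,8R,8′R)-syringaresinol mono-benzyl mono-triisopropylsilyl ether | COc1cc(cc(OC)c1OCc1ccccc1)[C@H]1OC[C@H]2[C@@H]1CO[C@@H]2c1cc(OC)c(O[Si](C(C)C)(C(C)C)C(C)C)c(OC)c1
A7 | alternative 3 | (R)-configured 1-(4-benzyloxy-3,5-dimethoxyphenyl)-1-(oxiran-2-yl)methyl (E)-3-[3,5-dimethoxy-4-(triisopropylsilyloxy)phenyl]allyl ether (epoxide carbon unspecified, it becomes the radical) | COc1cc(cc(OC)c1OCc1ccccc1)[C@H](C1CO1)OC/C=C/c1cc(OC)c(O[Si](C(C)C)(C(C)C)C(C)C)c(OC)c1
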